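**Plan**
- Target 19 is a 3-hydroxy-3,4-dibenzyl-γ-butyrolactone (ring numbering O1, C2(=O), C3, C4, C5). The retrosynthesis opens the O1–C2 lactone bond, replaces C3–OH by C3–B, then cuts C3–C4 and the CH2–aryl bond of the C3 benzyl arm in one operation. Last it cuts the CH2–aryl bond of the C4 benzyl arm and the two C–B bonds of an alkene diboration.
- Enabling feature: C3 carries an oxygen, the C2 carbon, C4 and a CH2–aryl group. This is the pattern left when a 2-borylallyl ether takes up an alkyl group migrating from boron at its internal carbon and an aryl group at its CH2.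
- Forward order: C5–C4 with the syringyl arm first (diboration of allyl benzyl ether, coupling at the primary boron), then the three-component coupling that creates C3, then C–B to C–OH, C2 alcohol to acid. The only ring, the lactone, closes last on debenzylation.
- Stereochemistry: C4 comes from the ligand-controlled diboration and is kept by the stereoretentive boron-to-carbon shift. C3 comes from the chiral palladium catalyst and is kept by stereoretentive C–B oxidation.

Key step: step 6

Remark: for the two catalytic asymmetric steps (2 and 6) the ligand antipode is assigned from the usual stereochemical models and is to be confirmed in a pilot run; the route depends on the configurations drawn, not on a particular ligand label.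

**Step 1**
Reactants: 1 4-bromo-2,6-dimethoxyphenol
Product: 2 2-(benzyloxy)-5-bromo-1,3-dimethoxybenzene
Conditions: BnBr, K2CO3, DMF, 60 °C
Reagents that add atoms: benzyl bromide, BrCc1ccccc1
Why: Williamson etherification of the acidic, flanked phenol with a reactive benzylic halide is routine and leaves the aryl bromide untouched.

**Step 2**
Reactants: 3 allyl benzyl ether; 2 2-(benzyloxy)-5-bromo-1,3-dimethoxybenzene
Product: 5 2-{(2S)-1-(benzyloxy)-3-[4-(benzyloxy)-3,5-dimethoxyphenyl]propan-2-yl}-4,4,5,5-tetramethyl-1,3,2-dioxaborolane, via vicinal bis(boronate) 4 (not isolated)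
Conditions: B2pin2, Pt(dba)3 (1 mol%), TADDOL-derived phenylphosphonite L* (1.2 mol%, antipode giving (S)-4), THF, 60 °C; then 2, Pd(OAc)2/RuPhos (2 mol%), KOH, THF–H2O, 70 °C
Reagents that add atoms: bis(pinacolato)diboron, CC1(C)OB(OC1(C)C)B1OC(C)(C)C(C)(C)O1
Why: Platinum-catalysed enantioselective syn-diboration of the terminal alkene sets C4 through face selection by the chiral phosphonite, and the primary boronate of the vicinal pair then undergoes the neighbour-assisted, site-selective Suzuki–Miyaura coupling with 2 while the secondary C–B bond and its configuration stay intact (diboration/cross-coupling cascade).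

**Step 3**
Reactants: 6 2-bromoprop-2-en-1-ol
Product: 7 [(2-bromoprop-2-en-1-yl)oxy](tert-butyl)dimethylsilane
Conditions: TBSCl, imidazole, CH2Cl2, 0 °C → rt
Reagents that add atoms: tert-butyldimethylsilyl chloride, CC(C)(C)[Si](C)(C)Cl
Why: Standard imidazole-promoted silylation of a primary allylic alcohol; the vinyl bromide is inert.

**Step 4**
Reactants: 8 4-(benzyloxy)-3-methoxybenzaldehyde
Product: 10 4-(benzyloxy)-3-methoxyphenol, via aryl formate 9 (not isolated)
Conditions: mCPBA, CH2Cl2, rt; then K2CO3 (cat.), MeOH, rt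
Reagents that add atoms: meta-chloroperoxybenzoic acid, OOC(=O)c1cccc(Cl)c1
Why: Baeyer–Villiger oxidation with a Dakin-type outcome: the electron-rich aryl group migrates in the Criegee intermediate to give the aryl formate, which mild methanolysis cleaves to the phenol.

**Step 5**
Reactants: 10 4-(benzyloxy)-3-methoxyphenol
Product: 11 4-(benzyloxy)-3-methoxyphenyl trifluoromethanesulfonate
Conditions: Tf2O, pyridine, CH2Cl2, 0 °C
Reagents that add atoms: trifluoromethanesulfonic anhydride, O=S(=O)(OS(=O)(=O)C(F)(F)F)C(F)(F)F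
Why: O-Sulfonylation of a phenol with triflic anhydride and pyridine is general and gives the electrophile needed for a cationic arylpalladium species.

**Step 6**
Reactants: 5 C4 boronate 2-{(2S)-1-(benzyloxy)-3-[4-(benzyloxy)-3,5-dimethoxyphenyl]propan-2-yl}-4,4,5,5-tetramethyl-1,3,2-dioxaborolane; 7 [(2-bromoprop-2-en-1-yl)oxy](tert-butyl)dimethylsilane; 11 4-(benzyloxy)-3-methoxyphenyl trifluoromethanesulfonate
Product: 14 tertiary pinacol boronate tert-butyl{[(2R,3R)-4-(benzyloxy)-2-[4-(benzyloxy)-3-methoxybenzyl]-3-[4-(benzyloxy)-3,5-dimethoxybenzyl]-2-(4,4,5,5-tetramethyl-1,3,2-dioxaborolan-2-yl)butyl]oxy}dimethylsilane, via alkenyllithium 12 (not isolated), via boron ate complex 13 (not isolated)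
Conditions: 7, t-BuLi (2.0 equiv), Et2O, −78 °C; 5, THF, −78 °C → rt; evaporate; 11, Pd(OAc)2 (5 mol%), MandyPhos-type ferrocenyl bisphosphine (6 mol%, antipode matched to C4), NaOTf (2 equiv), THF, 60 °C
Reagents that add atoms: none
Why: Proposed new method: oxidative addition of triflate 11 to the chiral Pd(0) bisphosphine gives a cationic arylpalladium(II) that binds the alkene of ate complex 13, whereupon C4 shifts anti from boron to the boron-bearing alkene carbon (new C3–C4 bond) as palladium bonds to the terminal CH2, and reductive elimination then joins that CH2 to the aryl group. The closest known reaction type is the palladium-catalysed enantioselective conjunctive cross-coupling of α-substituted alkenyl boron ate complexes with aryl triflates to tertiary boronic esters; a stereodefined β-benzyloxy secondary alkyl group migrating onto an alkene that carries a silyloxymethyl substituent has not been shown. No ring is closed. The new stereocentre C3 is set by the ferrocenyl bisphosphine, which decides the alkene face that palladium takes (both antipodes to be tried so that catalyst control is matched with the neighbouring C4 centre), while C4 keeps its configuration because 1,2-metallate shifts are retentive at the migrating carbon. The step needs the metallate shift to outrun direct alkenyl transmetalation (plain Suzuki arylation) and loss of benzyloxide from the ate complex, which the wide-bite-angle bisphosphine, the non-coordinating triflate, bromide scavenging by NaOTf and the poor leaving-group ability of alkoxide should secure. β-Hydride elimination from the alkylpalladium intermediate is excluded because its β-carbon (C3) is fully substituted.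

**Step 7**
Reactants: 14 tertiary pinacol boronate
Product: 15 (2S,3S)-4-(benzyloxy)-2-[4-(benzyloxy)-3-methoxybenzyl]-3-[4-(benzyloxy)-3,5-dimethoxybenzyl]-1-[(tert-butyldimethylsilyl)oxy]butan-2-ol
Conditions: 30% H2O2, aq. NaOH, THF, 0 °C → rt
Reagents that add atoms: hydrogen peroxide, OO
Why: Alkaline peroxide oxidation of an organoboronate moves C3 from boron to oxygen with retention, so the tertiary carbinol inherits the configuration fixed in step 6, and silyl and benzyl ethers are stable to it.

**Step 8**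
Reactants: 15 silyl ether of the tertiary alcohol
Product: 16 (2S,3S)-4-(benzyloxy)-2-[4-(benzyloxy)-3-methoxybenzyl]-3-[4-(benzyloxy)-3,5-dimethoxybenzyl]butane-1,2-diol
Conditions: TBAF, THF, 0 °C → rt
Reagents that add atoms: none
Why: Fluoride-driven desilylation cleaves the primary TBS ether and touches neither the benzyl ethers nor the stereocentres.

**Step 9**
Reactants: 16 primary/tertiary 1,2-diol
Product: 17 (2S,3S)-4-(benzyloxy)-2-[4-(benzyloxy)-3-methoxybenzyl]-3-[4-(benzyloxy)-3,5-dimethoxybenzyl]-2-hydroxybutanoic acid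
Conditions: TEMPO (10 mol%), NaClO2, NaOCl (cat.), MeCN–phosphate buffer (pH 6.7), 35 °C
Reagents that add atoms: sodium chlorite, [Na+].[O-]Cl=O
Why: TEMPO-catalysed chlorite oxidation takes only the primary alcohol through the aldehyde to the acid; the tertiary hydroxyl cannot be oxidised, the buffered medium should spare benzyl ethers and electron-rich rings, and neither stereocentre is enolisable (C3 quaternary, C4 β to the carbonyl).

**Step 10**
Reactants: 17 tri-O-benzyl α-hydroxy acid
Product: 19 (3S,4S)-3-hydroxy-4-(4-hydroxy-3,5-dimethoxybenzyl)-3-(4-hydroxy-3-methoxybenzyl)dihydrofuran-2(3H)-one, via trihydroxy acid 18 (not isolated)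
Conditions: H2 (1 atm), 10% Pd/C, EtOAc, rt; filter; TsOH (cat.), toluene, 40 °C
Reagents that add atoms: none
Why: Hydrogenolysis removes the two aryl and the one alkyl benzyl ether, and the freed C5 hydroxyl closes the five-membered lactone onto the acid (acid-catalysed lactonisation of a γ-hydroxy acid) without touching either stereocentre.

**Compound list**
1 | 4-bromo-2,6-dimethoxyphenol | COc1cc(Br)cc(OC)c1O | starting material
2 | 2-(benzyloxy)-5-bromo-1,3-dimethoxybenzene | COc1cc(Br)cc(OC)c1OCc1ccccc1 | intermediate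
3 | allyl benzyl ether | C=CCOCc1ccccc1 | starting material
4 | (S)-2,2'-[3-(benzyloxy)propane-1,2-diyl]bis(4,4,5,5-tetramethyl-1,3,2-dioxaborolane) | CC1(C)OB([C@H](COCc2ccccc2)CB2OC(C)(C)C(C)(C)O2)OC1(C)C | intermediate
5 | 2-{(2S)-1-(benzyloxy)-3-[4-(benzyloxy)-3,5-dimethoxyphenyl]propan-2-yl}-4,4,5,5-tetramethyl-1,3,2-dioxaborolane | CC1(C)OB([C@H](COCc2ccccc2)Cc2cc(OC)c(OCc3ccccc3)c(OC)c2)OC1(C)C | intermediate
6 | 2-bromoprop-2-en-1-ol (2-bromoallyl alcohol) | OCC(Br)=C | starting material
7 | [(2-bromoprop-2-en-1-yl)oxy](tert-butyl)dimethylsilane | C=C(Br)CO[Si](C)(C)C(C)(C)C | intermediate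
8 | 4-(benzyloxy)-3-methoxybenzaldehyde | COc1cc(C=O)ccc1OCc1ccccc1 | starting material
9 | 4-(benzyloxy)-3-methoxyphenyl formate | COc1cc(OC=O)ccc1OCc1ccccc1 | intermediate
10 | 4-(benzyloxy)-3-methoxyphenol | COc1cc(O)ccc1OCc1ccccc1 | intermediate
11 | 4-(benzyloxy)-3-methoxyphenyl trifluoromethanesulfonate | COc1cc(OS(=O)(=O)C(F)(F)F)ccc1OCc1ccccc1 | intermediate
12 | {3-[(tert-butyldimethylsilyl)oxy]prop-1-en-2-yl}lithium | [Li]C(=C)CO[Si](C)(C)C(C)(C)C | intermediate
13 | lithium {(2S)-1-(benzyloxy)-3-[4-(benzyloxy)-3,5-dimethoxyphenyl]propan-2-yl}{3-[(tert-butyldimethylsilyl)oxy]prop-1-en-2-yl}(pinacolato)borate | [Li+].C=C(CO[Si](C)(C)C(C)(C)C)[B-]1(OC(C)(C)C(C)(C)O1)[C@H](COCc1ccccc1)Cc1cc(OC)c(OCc2ccccc2)c(OC)c1 | intermediate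
14 | tert-butyl{[(2R,3R)-4-(benzyloxy)-2-[4-(benzyloxy)-3-methoxybenzyl]-3-[4-(benzyloxy)-3,5-dimethoxybenzyl]-2-(4,4,5,5-tetramethyl-1,3,2-dioxaborolan-2-yl)butyl]oxy}dimethylsilane | COc1cc(C[C@@](B2OC(C)(C)C(C)(C)O2)(CO[Si](C)(C)C(C)(C)C)[C@H](COCc2ccccc2)Cc2cc(OC)c(OCc3ccccc3)c(OC)c2)ccc1OCc1ccccc1 | intermediate
15 | (2S,3S)-4-(benzyloxy)-2-[4-(benzyloxy)-3-methoxybenzyl]-3-[4-(benzyloxy)-3,5-dimethoxybenzyl]-1-[(tert-butyldimethylsilyl)oxy]butan-2-ol | COc1cc(C[C@@](O)(CO[Si](C)(C)C(C)(C)C)[C@H](COCc2ccccc2)Cc2cc(OC)c(OCc3ccccc3)c(OC)c2)ccc1OCc1ccccc1 | intermediate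
16 | (2S,3S)-4-(benzyloxy)-2-[4-(benzyloxy)-3-methoxybenzyl]-3-[4-(benzyloxy)-3,5-dimethoxybenzyl]butane-1,2-diol | COc1cc(C[C@@](O)(CO)[C@H](COCc2ccccc2)Cc2cc(OC)c(OCc3ccccc3)c(OC)c2)ccc1OCc1ccccc1 | intermediate
17 | (2S,3S)-4-(benzyloxy)-2-[4-(benzyloxy)-3-methoxybenzyl]-3-[4-(benzyloxy)-3,5-dimethoxybenzyl]-2-hydroxybutanoic acid | COc1cc(C[C@@](O)(C(=O)O)[C@H](COCc2ccccc2)Cc2cc(OC)c(OCc3ccccc3)c(OC)c2)ccc1OCc1ccccc1 | intermediate
18 | (2S,3S)-2,4-dihydroxy-3-(4-hydroxy-3,5-dimethoxybenzyl)-2-(4-hydroxy-3-methoxybenzyl)butanoic acid | COc1cc(C[C@@](O)(C(=O)O)[C@H](CO)Cc2cc(OC)c(O)c(OC)c2)ccc1O | intermediate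
19 | (3S,4S)-3-hydroxy-4-(4-hydroxy-3,5-dimethoxybenzyl)-3-(4-hydroxy-3-methoxybenzyl)dihydrofuran-2(3H)-one | COc1cc(C[C@@]2(O)C(=O)OC[C@@H]2Cc2cc(OC)c(O)c(OC)c2)ccc1O | target

**Totals**
Total step count: 10. Longest linear sequence: 7 steps (1 → 2 → 5 → 14 → 15 → 16 → 17 → 19; the triflate branch 8 → 10 → 11 → 14 is equally long).

**Steps most likely to fail**

1. Step 6 (proposed new method). Several processes could defeat it:
   - transfer of the alkenyl group to palladium without migration;
   - slow migration of the hindered secondary group;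
   - loss of benzyloxide from the ate complex;
   - O-to-C silyl shift in the alkenyllithium if it warms above −78 °C;
   - mismatched facial selectivity.

   The fallback uses known chemistry, sets out from 5 and returns at diol 16, bypassing steps 7 and 8. Ate complex 13 is formed from 5 and 12 as before and is treated with iodine and then sodium methoxide (Zweifel olefination). This should give, with retention at C4, the 1,1-disubstituted alkene tert-butyl{[(3R)-4-(benzyloxy)-3-[4-(benzyloxy)-3,5-dimethoxybenzyl]-2-methylidenebutyl]oxy}dimethylsilane F1. TBAF frees the allylic alcohol (3R)-4-(benzyloxy)-3-[4-(benzyloxy)-3,5-dimethoxybenzyl]-2-methylidenebutan-1-ol F2. Sharpless asymmetric epoxidation (Ti(OiPr)4, diethyl tartrate antipode chosen by the mnemonic, t-BuOOH, CH2Cl2, −20 °C) then sets C3 under reagent control, giving the epoxy alcohol {(2S)-2-[(2S)-1-(benzyloxy)-3-[4-(benzyloxy)-3,5-dimethoxyphenyl]propan-2-yl]oxiran-2-yl}methanol F3. Finally [4-(benzyloxy)-3-methoxyphenyl]magnesium bromide F4, made from commercial 1-(benzyloxy)-4-bromo-2-methoxybenzene and magnesium, opens the epoxide at its unsubstituted CH2 under CuI catalysis in THF to give 16.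

2. Step 2. The diboration of an allylic ether may show insufficient facial selectivity. The β-benzyloxy boronate may lose benzyloxide or protodeboronate in hot aqueous KOH. Coupling may also occur at the secondary boron.

   The fallback sets out from bromide 2 and returns at 5. Benzyl propargyl ether is hydroborated with pinacolborane (Cp2ZrHCl cat.) to (E)-2-[3-(benzyloxy)prop-1-en-1-yl]-4,4,5,5-tetramethyl-1,3,2-dioxaborolane F5. Suzuki–Miyaura coupling of F5 with 2 (Pd(dppf)Cl2, K3PO4, dioxane–H2O, 80 °C) gives 2-(benzyloxy)-5-[(E)-3-(benzyloxy)prop-1-en-1-yl]-1,3-dimethoxybenzene F6. A copper-catalysed enantioselective protoboration (CuCl, NaOt-Bu, chiral NHC or bisphosphine ligand, B2pin2, MeOH, THF) then converts F6 into 5. The aryl group should direct copper to the benzylic carbon and boron to the carbon next to CH2OBn.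

3. Step 9. The α-hydroxy aldehyde stage may suffer C–C cleavage or over-oxidation, the electron-rich rings may be chlorinated by hypochlorite, or the neopentyl-type alcohol may convert incompletely.

   The fallback sets out from 16 and returns at 17. It splits the change into two separate oxidations through an isolated intermediate and uses neither an oxoammonium salt nor hypochlorite. Parikh–Doering oxidation (SO3·pyridine, DMSO, i-Pr2NEt, CH2Cl2, 0 °C) stops at (2S,3S)-4-(benzyloxy)-2-[4-(benzyloxy)-3-methoxybenzyl]-3-[4-(benzyloxy)-3,5-dimethoxybenzyl]-2-hydroxybutanal F7. Pinnick oxidation (NaClO2, NaH2PO4, 2-methyl-2-butene, t-BuOH–H2O) then gives 17.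

**Further compounds**
F1 | step 6 | tert-butyl{[(3R)-4-(benzyloxy)-3-[4-(benzyloxy)-3,5-dimethoxybenzyl]-2-methylidenebutyl]oxy}dimethylsilane | C=C(CO[Si](C)(C)C(C)(C)C)[C@H](COCc1ccccc1)Cc1cc(OC)c(OCc2ccccc2)c(OC)c1
F2 | step 6 | (3R)-4-(benzyloxy)-3-[4-(benzyloxy)-3,5-dimethoxybenzyl]-2-methylidenebutan-1-ol | C=C(CO)[C@H](COCc1ccccc1)Cc1cc(OC)c(OCc2ccccc2)c(OC)c1
F3 | step 6 | {(2S)-2-[(2S)-1-(benzyloxy)-3-[4-(benzyloxy)-3,5-dimethoxyphenyl]propan-2-yl]oxiran-2-yl}methanol | OC[C@]1(CO1)[C@H](COCc1ccccc1)Cc1cc(OC)c(OCc2ccccc2)c(OC)c1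
F4 | step 6 | [4-(benzyloxy)-3-methoxyphenyl]magnesium bromide | COc1cc([Mg]Br)ccc1OCc1ccccc1
F5 | step 2 | (E)-2-[3-(benzyloxy)prop-1-en-1-yl]-4,4,5,5-tetramethyl-1,3,2-dioxaborolane | CC1(C)OB(/C=C/COCc2ccccc2)OC1(C)C
F6 | step 2 | 2-(benzyloxy)-5-[(E)-3-(benzyloxy)prop-1-en-1-yl]-1,3-dimethoxybenzene | COc1cc(/C=C/COCc2ccccc2)cc(OC)c1OCc1ccccc1
F7 | step 9 | (2S,3S)-4-(benzyloxy)-2-[4-(benzyloxy)-3-methoxybenzyl]-3-[4-(benzyloxy)-3,5-dimethoxybenzyl]-2-hydroxybutanal | COc1cc(C[C@@](O)(C=O)[C@H](COCc2ccccc2)Cc2cc(OC)c(OCc3ccccc3)c(OC)c2)ccc1OCc1ccccc1
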